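**Strategy.** The route rests on disconnecting the bond between the guaiacyl ring and C2 of the oxolane ring (O1, C2–C5), the benzylic O–CH carbon next to spiro carbon C3. Carrying C3 as an exocyclic methylene makes C2 the formyl carbon of a 2-substituted acrolein whose C5 bears a tosylate. In one flask, catalyst-controlled arylzinc addition forms the aryl–C2 bond and sets C2, and the resulting alkoxide closes the oxolane at C5 (5-exo-tet), giving the 2,4-cis ring. The key step thus exploits C2 being both benzylic and bound to ring oxygen O1 beside sp2 C3. Because aryl and benzyl then flank C3 on one face, late epoxidation places the spiro-oxirane oxygen anti to both.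

Key step: step 10

Remarks: TIPS = triisopropylsilyl. O1 and C2–C5 are the oxolane atoms of the target (C2 aryl-bearing, C3 spiro, C4 benzyl-bearing). Assumption: (−)-MIB, (2S)-(−)-3-exo-(morpholino)isoborneol, directs aryl transfer to the Si face of aldehyde 13 as it does in its other organozinc additions; its enantiomer would be used if the sense on this substrate were the reverse.

Step 1
Reactants: 1 isovanillin (3-hydroxy-4-methoxybenzaldehyde)
Product: 2 4-methoxy-3-(triisopropylsilyloxy)benzaldehyde
Conditions: TIPSCl, imidazole, DMF, rt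
Reagents that add atoms: chlorotriisopropylsilane (TIPSCl), CC(C)[Si](Cl)(C(C)C)C(C)C
Why: Imidazole-mediated O-silylation of the phenol; TIPS is chosen because it should survive NaHMDS, SeO2, organolithium and t-BuOK and leave with fluoride at the end.

Step 2
Reactants: 2 4-methoxy-3-(triisopropylsilyloxy)benzaldehyde
Product: 3 [4-methoxy-3-(triisopropylsilyloxy)phenyl]methanol
Conditions: NaBH4, MeOH, 0 °C
Reagents that add atoms: none
Why: Borohydride reduction of the aldehyde, which leaves the aryl silyl ether untouched.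

Step 3
Reactants: 3 [4-methoxy-3-(triisopropylsilyloxy)phenyl]methanol
Product: 4 [5-(bromomethyl)-2-methoxyphenoxy]triisopropylsilane
Conditions: CBr4, PPh3, CH2Cl2, 0 °C
Reagents that add atoms: tetrabromomethane, BrC(Br)(Br)Br
Why: Appel bromination under neutral conditions should give the electron-rich benzyl bromide, which is used without storage.

Step 4
Reactants: 5 (R)-4-benzyloxazolidin-2-one; 6 3-methylbut-2-enoyl chloride
Product: 8 (R)-4-benzyl-3-(3-methylbut-2-enoyl)oxazolidin-2-one, via lithium oxazolidinide 7 (not isolated)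
Conditions: n-BuLi, THF, −78 °C; then 6, −78 → 0 °C
Reagents that add atoms: none
Why: N-acylation of the lithiated oxazolidinone by the acid chloride (standard auxiliary loading).

Step 5
Reactants: 8 (R)-4-benzyl-3-(3-methylbut-2-enoyl)oxazolidin-2-one; 4 [5-(bromomethyl)-2-methoxyphenoxy]triisopropylsilane
Product: 10 (R)-4-benzyl-3-[(2R)-2-{[4-methoxy-3-(triisopropylsilyloxy)phenyl]methyl}-3-methylbut-3-enoyl]oxazolidin-2-one, via sodium dienolate 9 (not isolated)
Conditions: NaHMDS, THF, −78 °C; then 4, −78 → −40 °C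
Reagents that add atoms: none
Why: Deconjugative Evans alkylation: γ-deprotonation gives the chelated (Z)-dienolate, which is alkylated kinetically at the α-carbon on the face opposite the auxiliary benzyl group, setting the (R) centre (C4 of the target) and leaving an isopropenyl group.

Step 6
Reactants: 10 the alkylated imide
Product: 11 (2R)-2-{[4-methoxy-3-(triisopropylsilyloxy)phenyl]methyl}-3-methylbut-3-en-1-ol
Conditions: LiBH4, MeOH (1 equiv), THF, 0 °C
Reagents that add atoms: none
Why: Reductive cleavage of the exocyclic imide carbonyl gives the primary alcohol (future C5) without enolisation of the stereocentre, and the auxiliary is recovered.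

Step 7
Reactants: 11 the homoallylic alcohol
Product: 12 (2R)-2-{[4-methoxy-3-(triisopropylsilyloxy)phenyl]methyl}-3-methylbut-3-en-1-yl 4-methylbenzenesulfonate
Conditions: TsCl, Et3N, DMAP (cat.), CH2Cl2, 0 °C → rt
Reagents that add atoms: 4-methylbenzenesulfonyl chloride (TsCl), Cc1ccc(S(=O)(=O)Cl)cc1
Why: Sulfonylation of the unhindered primary alcohol installs the leaving group for the later ring closure.

Step 8
Reactants: 12 the isopropenyl tosylate
Product: 13 (2R)-3-formyl-2-{[4-methoxy-3-(triisopropylsilyloxy)phenyl]methyl}but-3-en-1-yl 4-methylbenzenesulfonate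
Conditions: SeO2, 1,4-dioxane, 80 °C
Reagents that add atoms: selenium dioxide, O=[Se]=O
Why: Riley allylic oxidation (ene reaction at the terminal CH2, [2,3]-shift, further oxidation) should turn the methyl group of the 1,1-disubstituted alkene into the formyl group, the methyl C–H being preferred over the hindered tertiary C–H at the stereocentre.

Step 9
Reactants: 14 4-bromo-2-methoxyphenol
Product: 15 (4-bromo-2-methoxyphenoxy)triisopropylsilane
Conditions: TIPSCl, imidazole, DMF, rt
Reagents that add atoms: chlorotriisopropylsilane (TIPSCl), CC(C)[Si](Cl)(C(C)C)C(C)C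
Why: Imidazole-mediated O-silylation of the phenol masks it for the halogen–metal exchange.

Step 10
Reactants: 15 (4-bromo-2-methoxyphenoxy)triisopropylsilane; 13 the enal tosylate
Product: 19 (2R,4R)-2-[3-methoxy-4-(triisopropylsilyloxy)phenyl]-4-{[4-methoxy-3-(triisopropylsilyloxy)phenyl]methyl}-3-methylideneoxolane, via aryllithium 16 (not isolated), via arylbutylzinc 17 (not isolated), via zinc alkoxide 18 (not isolated)
Conditions: 15, n-BuLi, t-BuOMe, −78 °C; ZnCl2, then n-BuLi, −78 → 0 °C; TEEDA, toluene; (−)-MIB (5 mol %), 13, 0 °C; then t-BuOK, THF, 0 °C → rt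
Reagents that add atoms: none
Why: Bromine–lithium exchange and transmetalation give the mixed arylbutylzinc 17, which transfers only its aryl group to the formyl carbon of 13 inside the chiral zinc amino-alkoxide of (−)-MIB (catalytic asymmetric arylation of an aldehyde), so the aryl–C2 bond and the C2 stereocentre form together. C2 is set by the catalyst, which should deliver aryl to the Si face and give the (R)-carbinol as zinc alkoxide 18; the C4 centre, separated from the carbonyl by sp2 C3, should exert little bias. t-BuOK then converts 18 into a zincate/potassium alkoxide that displaces the primary tosylate at C5 in a 5-exo-tet Williamson closure of the oxolane (O1–C5); neither stereocentre is touched, so the 2,4-cis ring results. The step needs 1,2- over 1,4-addition (secured by carbonyl activation in the zinc amino-alkoxide and the absence of Cu or Ni), catalysed over background addition (TEEDA sequesters LiCl), and O-alkylation over E2 loss of tosylate (favoured by the intramolecular five-membered closure).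

Step 11
Reactants: 19 the 3-methylideneoxolane
Product: 20 (3S,4S,7S)-4-[3-methoxy-4-(triisopropylsilyloxy)phenyl]-7-{[4-methoxy-3-(triisopropylsilyloxy)phenyl]methyl}-1,5-dioxaspiro[2.4]heptane
Conditions: mCPBA, NaHCO3, CH2Cl2, 0 °C
Reagents that add atoms: 3-chloroperoxybenzoic acid (mCPBA), OOC(=O)c1cccc(Cl)c1
Why: Prilezhaev epoxidation of the 1,1-disubstituted alkene; the cis aryl (C2) and benzyl (C4) groups shield one face of C3, so the peracid should approach from the other face and place the oxirane oxygen anti to both, which is the (3S) spiro centre.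

Step 12
Reactants: 20 the bis-silyl spiro-epoxide
Product: 21 (3S,4S,7S)-4-(4-hydroxy-3-methoxyphenyl)-7-[(3-hydroxy-4-methoxyphenyl)methyl]-1,5-dioxaspiro[2.4]heptane (CNP0184956.1)
Conditions: TBAF, AcOH, THF, 0 °C
Reagents that add atoms: none
Why: Fluoride cleavage of both aryl silyl ethers; acetic acid buffering keeps the phenoxide concentration low, so the oxirane and the benzylic ether should stay intact.

**Compound list**

1 | isovanillin (3-hydroxy-4-methoxybenzaldehyde) | COc1ccc(C=O)cc1O | starting material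
2 | 4-methoxy-3-(triisopropylsilyloxy)benzaldehyde | COc1ccc(C=O)cc1O[Si](C(C)C)(C(C)C)C(C)C | intermediate
3 | [4-methoxy-3-(triisopropylsilyloxy)phenyl]methanol | COc1ccc(CO)cc1O[Si](C(C)C)(C(C)C)C(C)C | intermediate
4 | [5-(bromomethyl)-2-methoxyphenoxy]triisopropylsilane | COc1ccc(CBr)cc1O[Si](C(C)C)(C(C)C)C(C)C | intermediate
5 | (R)-4-benzyloxazolidin-2-one | O=C1N[C@H](Cc2ccccc2)CO1 | starting material
6 | 3-methylbut-2-enoyl chloride | CC(C)=CC(=O)Cl | starting material
7 | lithium salt of (R)-4-benzyloxazolidin-2-one | [Li+].O=C1[N-][C@H](Cc2ccccc2)CO1 | intermediate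
8 | (R)-4-benzyl-3-(3-methylbut-2-enoyl)oxazolidin-2-one | CC(C)=CC(=O)N1[C@H](Cc2ccccc2)COC1=O | intermediate
9 | sodium (Z)-dienolate of 8 | [Na+].C=C(C)/C=C(\[O-])N1[C@H](Cc2ccccc2)COC1=O | intermediate
10 | (R)-4-benzyl-3-[(2R)-2-{[4-methoxy-3-(triisopropylsilyloxy)phenyl]methyl}-3-methylbut-3-enoyl]oxazolidin-2-one | C=C(C)[C@@H](Cc1ccc(OC)c(O[Si](C(C)C)(C(C)C)C(C)C)c1)C(=O)N1[C@H](Cc2ccccc2)COC1=O | intermediate
11 | (2R)-2-{[4-methoxy-3-(triisopropylsilyloxy)phenyl]methyl}-3-methylbut-3-en-1-ol | C=C(C)[C@@H](Cc1ccc(OC)c(O[Si](C(C)C)(C(C)C)C(C)C)c1)CO | intermediate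
12 | (2R)-2-{[4-methoxy-3-(triisopropylsilyloxy)phenyl]methyl}-3-methylbut-3-en-1-yl 4-methylbenzenesulfonate | C=C(C)[C@@H](Cc1ccc(OC)c(O[Si](C(C)C)(C(C)C)C(C)C)c1)COS(=O)(=O)c1ccc(C)cc1 | intermediate
13 | (2R)-3-formyl-2-{[4-methoxy-3-(triisopropylsilyloxy)phenyl]methyl}but-3-en-1-yl 4-methylbenzenesulfonate | C=C(C=O)[C@@H](Cc1ccc(OC)c(O[Si](C(C)C)(C(C)C)C(C)C)c1)COS(=O)(=O)c1ccc(C)cc1 | intermediate
14 | 4-bromo-2-methoxyphenol | COc1cc(Br)ccc1O | starting material
15 | (4-bromo-2-methoxyphenoxy)triisopropylsilane | COc1cc(Br)ccc1O[Si](C(C)C)(C(C)C)C(C)C | intermediate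
16 | [3-methoxy-4-(triisopropylsilyloxy)phenyl]lithium | COc1cc([Li])ccc1O[Si](C(C)C)(C(C)C)C(C)C | intermediate
17 | butyl[3-methoxy-4-(triisopropylsilyloxy)phenyl]zinc | CCCC[Zn]c1ccc(O[Si](C(C)C)(C(C)C)C(C)C)c(OC)c1 | intermediate
18 | butylzinc alkoxide of (2R)-3-{(R)-hydroxy[3-methoxy-4-(triisopropylsilyloxy)phenyl]methyl}-2-{[4-methoxy-3-(triisopropylsilyloxy)phenyl]methyl}but-3-en-1-yl 4-methylbenzenesulfonate | CCCC[Zn]O[C@@H](c1ccc(O[Si](C(C)C)(C(C)C)C(C)C)c(OC)c1)C(=C)[C@@H](Cc1ccc(OC)c(O[Si](C(C)C)(C(C)C)C(C)C)c1)COS(=O)(=O)c1ccc(C)cc1 | intermediate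
19 | (2R,4R)-2-[3-methoxy-4-(triisopropylsilyloxy)phenyl]-4-{[4-methoxy-3-(triisopropylsilyloxy)phenyl]methyl}-3-methylideneoxolane (2,4-cis) | COc1ccc(C[C@H]2CO[C@@H](c3ccc(O[Si](C(C)C)(C(C)C)C(C)C)c(OC)c3)C2=C)cc1O[Si](C(C)C)(C(C)C)C(C)C | intermediate
20 | (3S,4S,7S)-4-[3-methoxy-4-(triisopropylsilyloxy)phenyl]-7-{[4-methoxy-3-(triisopropylsilyloxy)phenyl]methyl}-1,5-dioxaspiro[2.4]heptane | COc1ccc(C[C@H]2CO[C@@H](c3ccc(O[Si](C(C)C)(C(C)C)C(C)C)c(OC)c3)[C@@]23CO3)cc1O[Si](C(C)C)(C(C)C)C(C)C | intermediate
21 | (3S,4S,7S)-4-(4-hydroxy-3-methoxyphenyl)-7-[(3-hydroxy-4-methoxyphenyl)methyl]-1,5-dioxaspiro[2.4]heptane | COc1ccc(C[C@H]2CO[C@@H](c3ccc(O)c(OC)c3)[C@@]23CO3)cc1O | target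

**Totals.** Total step count: 12. Longest linear sequence: 10 steps (steps 1, 2, 3, 5, 6, 7, 8, 10, 11, 12 from isovanillin).

**Steps most likely to fail**

Step 10. The catalyst may not override uncatalysed aryl transfer, so facial control at C2 could be poor. The zinc-bound alkoxide may also close the ring too slowly, leaving room for E2 loss of the tosylate or base-induced migration of the exocyclic double bond into conjugation. The fallback moves stereocontrol from catalyst to substrate and sets out from enal 13. Amine-catalysed asymmetric epoxidation (aqueous H2O2, a 9-amino-9-deoxy-epi-cinchona alkaloid salt, the pseudo-enantiomer that gives the (S)-oxirane) should give the epoxy aldehyde F1. Addition of aryllithium 16 (from 15 and n-BuLi) in THF at −78 °C is expected to follow the polar Felkin–Anh model, with aryl entering anti to the oxirane C–O bond, and to give the hydroxy epoxide F2 as its lithium alkoxide. Warming with DMPU should close the oxolane by displacement of the tosylate. This fallback comes back to the route at 20, and step 11 is then not needed.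

Step 8. The ene step may attack the tertiary allylic C–H instead of the methyl group, stop at the allylic alcohol, or over-oxidise. The fallback sets out from 12 and brings in the oxygen by epoxidation. mCPBA (NaHCO3, CH2Cl2) should give the 2-methyloxirane F3 as both epimers at the new centre, which is removed again. Diethylaluminium 2,2,6,6-tetramethylpiperidide (toluene, 0 °C) should abstract a proton from the unhindered methyl group and open the ring to the allylic alcohol F4. MnO2 oxidation then gives 13, where the route is rejoined.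

Step 5. The dienolate may be alkylated at the γ-carbon, or the β,γ-double bond may move back into conjugation, eroding yield and stereochemical purity. The fallback uses a classical Evans alkylation of a saturated enolate and builds the acrolein afterwards; it sets out from 5 and 4. Acylation of 5 (n-BuLi, then pent-4-enoyl chloride) gives the pentenoyl imide F5. Its sodium enolate (NaHMDS, −78 °C) is alkylated by 4 anti to the auxiliary benzyl group to give the benzylated imide F6. LiBH4 gives the alcohol F7, and TsCl/Et3N gives the tosylate F8. Lemieux–Johnson cleavage (OsO4 cat., NaIO4, 2,6-lutidine) gives the aldehyde F9. α-Methylenation with Eschenmoser's salt and Et3N gives 13, where the route is rejoined; steps 6–8 are bypassed.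

**Further compounds**

F1 | step 10 | (2S)-2-[(2S)-2-formyloxiran-2-yl]-3-[4-methoxy-3-(triisopropylsilyloxy)phenyl]propyl 4-methylbenzenesulfonate | O=C[C@@]1(CO1)[C@@H](Cc1ccc(OC)c(O[Si](C(C)C)(C(C)C)C(C)C)c1)COS(=O)(=O)c1ccc(C)cc1
F2 | step 10 | (2S)-2-[(2S)-2-{(S)-hydroxy[3-methoxy-4-(triisopropylsilyloxy)phenyl]methyl}oxiran-2-yl]-3-[4-methoxy-3-(triisopropylsilyloxy)phenyl]propyl 4-methylbenzenesulfonate (formed as its lithium alkoxide) | O[C@@H](c1ccc(O[Si](C(C)C)(C(C)C)C(C)C)c(OC)c1)[C@@]1(CO1)[C@@H](Cc1ccc(OC)c(O[Si](C(C)C)(C(C)C)C(C)C)c1)COS(=O)(=O)c1ccc(C)cc1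
F3 | step 8 | (2S)-3-[4-methoxy-3-(triisopropylsilyloxy)phenyl]-2-(2-methyloxiran-2-yl)propyl 4-methylbenzenesulfonate (both epimers at the oxirane carbon) | CC1(CO1)[C@@H](Cc1ccc(OC)c(O[Si](C(C)C)(C(C)C)C(C)C)c1)COS(=O)(=O)c1ccc(C)cc1
F4 | step 8 | (2R)-3-(hydroxymethyl)-2-{[4-methoxy-3-(triisopropylsilyloxy)phenyl]methyl}but-3-en-1-yl 4-methylbenzenesulfonate | C=C(CO)[C@@H](Cc1ccc(OC)c(O[Si](C(C)C)(C(C)C)C(C)C)c1)COS(=O)(=O)c1ccc(C)cc1
F5 | step 5 | (R)-4-benzyl-3-(pent-4-enoyl)oxazolidin-2-one | C=CCCC(=O)N1[C@H](Cc2ccccc2)COC1=O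
F6 | step 5 | (R)-4-benzyl-3-[(2S)-2-{[4-methoxy-3-(triisopropylsilyloxy)phenyl]methyl}pent-4-enoyl]oxazolidin-2-one | C=CC[C@@H](Cc1ccc(OC)c(O[Si](C(C)C)(C(C)C)C(C)C)c1)C(=O)N1[C@H](Cc2ccccc2)COC1=O
F7 | step 5 | (2S)-2-{[4-methoxy-3-(triisopropylsilyloxy)phenyl]methyl}pent-4-en-1-ol | C=CC[C@@H](Cc1ccc(OC)c(O[Si](C(C)C)(C(C)C)C(C)C)c1)CO
F8 | step 5 | (2S)-2-{[4-methoxy-3-(triisopropylsilyloxy)phenyl]methyl}pent-4-en-1-yl 4-methylbenzenesulfonate | C=CC[C@@H](Cc1ccc(OC)c(O[Si](C(C)C)(C(C)C)C(C)C)c1)COS(=O)(=O)c1ccc(C)cc1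
F9 | step 5 | (2R)-2-{[4-methoxy-3-(triisopropylsilyloxy)phenyl]methyl}-4-oxobutyl 4-methylbenzenesulfonate | O=CC[C@@H](Cc1ccc(OC)c(O[Si](C(C)C)(C(C)C)C(C)C)c1)COS(=O)(=O)c1ccc(C)cc1
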